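The route rests on forming the tertiary C4–O bond of ring A (the six-membered carbocycle: C1 ketone, C2 nitrogen-bearing, C3, C4, C5 carbinol, C6) by an allylic transposition. It exploits the fact that the tertiary oxygen on C4 lies one carbon beyond the C2=C3 double bond and on the same ring face as the hydroxyl on C5. In one operation a palladium allyl spanning C2–C4 is closed by a CO2 unit held on the C5 oxygen, which makes the C4–O bond, the quaternary stereocentre, the cis-diol (as cyclic carbonate) and the C2=C3 alkene. The precursor is a cyclohexene with cis C2 acetate and C5 hydroxyl and a silylated alkyne on C4.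

Key step: step 7

Remark: the lipase in step 2 is assumed to cleave the (R)-configured ester of the meso diacetate, the usual preference of lipases for secondary acetates flanked by an alkene and a CH2 group.

Ring A atoms are numbered C1–C6 as in the target throughout the Why lines.

**Ring A up to the iodoenone**

Step 1
Reactants: 1 cyclohexa-1,3-diene
Product: 2 cis-cyclohex-2-ene-1,4-diyl diacetate (meso)
Conditions: Pd(OAc)2 (5 mol %), LiCl (0.2 equiv), LiOAc, p-benzoquinone (2 equiv), AcOH, 25 °C
Reagents that add atoms: acetic acid, CC(=O)O; lithium acetate, [Li+].CC(=O)[O-]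
Why: Palladium-catalysed 1,4-diacetoxylation of a 1,3-diene: acetate adds anti to divalent palladium to give an allyl complex, and because chloride occupies the metal the second acetate also attacks from outside, anti to palladium, so both C–O bonds end on one face (cis, meso) while benzoquinone reoxidises the zerovalent palladium.

Step 2
Reactants: 2 cis-cyclohex-2-ene-1,4-diyl diacetate
Product: 3 (1S,4R)-4-hydroxycyclohex-2-en-1-yl acetate
Conditions: Candida antarctica lipase B (immobilised), phosphate buffer pH 7, 25 °C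
Reagents that add atoms: none
Why: Enzymatic desymmetrisation (enantiotopic-group-selective ester hydrolysis) of the meso diacetate: the lipase cleaves the ester on the (R)-configured carbon, so the surviving acetate sits on the (S)-carbon that becomes C2 of ring A and both stereocentres of 3 are fixed at once.

Step 3
Reactants: 3 (1S,4R)-4-hydroxycyclohex-2-en-1-yl acetate
Product: 4 (S)-4-oxocyclohex-2-en-1-yl acetate
Conditions: Dess–Martin periodinane (1.2 equiv), NaHCO3, CH2Cl2, 0 to 25 °C
Reagents that add atoms: none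
Why: Dess–Martin oxidation of a secondary allylic alcohol under buffered, near-neutral conditions that should leave the acetoxy-bearing stereocentre untouched.

Step 4
Reactants: 4 (S)-4-oxocyclohex-2-en-1-yl acetate
Product: 5 (S)-3-iodo-4-oxocyclohex-2-en-1-yl acetate
Conditions: I2 (2 equiv), pyridine/CH2Cl2 1:1, 0 to 25 °C
Reagents that add atoms: iodine, II
Why: Alpha-iodination of an enone by conjugate addition of pyridine, iodination of the enolate and loss of pyridine (a Baylis–Hillman-type sequence), a standard reaction of 4-oxygenated cyclohexenones that does not involve the acetoxy-bearing carbon.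

Step 5
Reactants: 5 (S)-3-iodo-4-oxocyclohex-2-en-1-yl acetate; 6 (triisopropylsilyl)acetylene
Product: 7 (S)-4-oxo-3-[(triisopropylsilyl)ethynyl]cyclohex-2-en-1-yl acetate
Conditions: PdCl2(PPh3)2 (3 mol %), CuI (6 mol %), iPr2NH (3 equiv), THF, 0 °C
Reagents that add atoms: none
Why: Sonogashira coupling, which is fast at 0 °C for an electron-poor alpha-iodoenone, so the base-sensitive acetoxy enone should see the amine only briefly.

Step 6
Reactants: 7 (S)-4-oxo-3-[(triisopropylsilyl)ethynyl]cyclohex-2-en-1-yl acetate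
Product: 8 (1S,4R)-4-hydroxy-3-[(triisopropylsilyl)ethynyl]cyclohex-2-en-1-yl acetate (cis)
Conditions: NaBH4 (1.1 equiv), CeCl3·7H2O (1.1 equiv), MeOH, −78 °C
Reagents that add atoms: none
Why: Luche 1,2-reduction: hydride should add axially to the half-chair in which the C2 acetoxy group is pseudoaxial, on the face away from it, so the new C5 hydroxyl ends cis to the acetate, and the short, cold reaction spares ester, alkyne and silyl group.

Step 7
Reactants: 8 (1S,4R)-4-hydroxy-3-[(triisopropylsilyl)ethynyl]cyclohex-2-en-1-yl acetate; 9 carbon dioxide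
Product: 11 (3aR,7aR)-3a-[(triisopropylsilyl)ethynyl]-3a,6,7,7a-tetrahydro-1,3-benzodioxol-2-one, via C5 hydrogen carbonate 10 (not isolated)
Conditions: Pd(PPh3)4 (5 mol %), CO2 (1 atm), DBU (1.2 equiv), MeCN, 25 to 40 °C
Reagents that add atoms: none
Why: DBU and CO2 convert the C5 hydroxyl into its carbonate anion 10, while zerovalent palladium ionises the allylic C2 acetate with inversion (Tsuji–Trost) to an allyl complex over C2–C3–C4 that carries the metal on the ring face opposite the C5 oxygen. The carbonate oxygen then attacks C4 from outside, anti to palladium, which forms the C4–O bond, moves the alkene to C2=C3 and releases the catalyst. The closest known reaction type is the palladium-catalysed carboxylative cyclisation of vinyl epoxides, or of 4-(alkoxycarbonyloxy)alk-2-en-1-ols, with CO2 to vinyl cyclic carbonates, which passes through the same allyl-alkoxide/CO2 species. The one ring closed, the five-membered cyclic carbonate, forms by 5-exo attack of oxygen on the allyl terminus and is cis-fused. The new quaternary stereocentre C4 is controlled by the C2 acetate through double inversion (oxygen enters on the face the acetate left), and that face is the one carrying the C5 oxygen. The step needs attack at C4 and not C2, secured by the tether (C2 would require a bridged seven-membered ring), and closure faster than beta-hydride loss, favoured by the CO2 atmosphere; the bulky silyl group also shields the alkyne terminus from propargylic ionisation of the product.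

Step 8
Reactants: 11 (3aR,7aR)-3a-[(triisopropylsilyl)ethynyl]-3a,6,7,7a-tetrahydro-1,3-benzodioxol-2-one
Product: 12 (3aR,7aR)-3a-[(triisopropylsilyl)ethynyl]-7,7a-dihydro-1,3-benzodioxole-2,6(3aH)-dione
Conditions: Rh2(cap)4 (dirhodium tetracaprolactamate, 1 mol %), tBuOOH (70% in water, 5 equiv), 1,2-dichloroethane, 40 °C
Reagents that add atoms: tert-butyl hydroperoxide, CC(C)(C)OO
Why: Dirhodium-catalysed allylic C–H oxidation (tert-butylperoxyl radical chain, the mixed peroxide collapsing to the ketone): C1 carries the only allylic hydrogens and the far end of the allyl radical, C3, is shielded by the fully substituted C4, so the carbonyl should form at C1 with the alkene left at C2=C3, while carbonate, silylalkyne and both stereocentres are inert.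

Step 9
Reactants: 12 (3aR,7aR)-3a-[(triisopropylsilyl)ethynyl]-7,7a-dihydro-1,3-benzodioxole-2,6(3aH)-dione
Product: 13 (3aR,7aR)-5-iodo-3a-[(triisopropylsilyl)ethynyl]-7,7a-dihydro-1,3-benzodioxole-2,6(3aH)-dione
Conditions: I2 (2 equiv), pyridine/CH2Cl2 1:1, 0 to 25 °C
Reagents that add atoms: iodine, II
Why: Alpha-iodination of the enone as in step 4 (pyridine adds at C3, iodine enters at C2, pyridine leaves), a reaction known for cyclohexenones with a quaternary C4, and pyridine is too weak a base to expel the C5 carbonate oxygen.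

**Side-chain amide**

Step 10
Reactants: 14 hexanoyl chloride; 15 (R)-4-benzyloxazolidin-2-one
Product: 16 (R)-4-benzyl-3-hexanoyloxazolidin-2-one
Conditions: n-BuLi (1.05 equiv), THF, −78 °C; then 14, −78 to 0 °C
Reagents that add atoms: none
Why: N-Acylation of the lithiated oxazolidinone by an acid chloride, the standard attachment of an Evans auxiliary.

Step 11
Reactants: 16 (R)-4-benzyl-3-hexanoyloxazolidin-2-one
Product: 17 (R)-4-benzyl-3-[(R)-2-methylhexanoyl]oxazolidin-2-one
Conditions: NaHMDS (1.1 equiv), THF, −78 °C; MeI (3 equiv), −78 °C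
Reagents that add atoms: iodomethane, CI
Why: Evans asymmetric alkylation: the chelated Z-enolate is methylated on the face opposite the benzyl group, which with the (R)-auxiliary should give the (R)-configured alpha-carbon.

Step 12
Reactants: 17 (R)-4-benzyl-3-[(R)-2-methylhexanoyl]oxazolidin-2-one
Product: 18 (R)-2-methylhexan-1-ol
Conditions: LiBH4 (1.2 equiv), H2O (1.2 equiv), Et2O, 0 °C
Reagents that add atoms: none
Why: Reductive cleavage of the N-acyl oxazolidinone by LiBH4 at the exocyclic carbonyl, which frees the primary alcohol without touching the alpha-stereocentre and returns the auxiliary.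

Step 13
Reactants: 18 (R)-2-methylhexan-1-ol; 19 ethyl 2-(triphenylphosphoranylidene)propanoate
Product: 21 ethyl (R,E)-2,4-dimethyloct-2-enoate, via (R)-2-methylhexanal 20 (not isolated)
Conditions: Dess–Martin periodinane (1.2 equiv), CH2Cl2, 0 to 25 °C; then 19 (1.5 equiv), 25 to 40 °C
Reagents that add atoms: none
Why: Dess–Martin oxidation followed in the same flask by a Wittig reaction with a stabilised ylide, which should give the (E)-trisubstituted alkene and consumes the epimerisable aldehyde without isolation.

Step 14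
Reactants: 21 ethyl (R,E)-2,4-dimethyloct-2-enoate
Product: 22 (R,E)-2,4-dimethyloct-2-enamide
Conditions: AlMe3 (3 equiv), NH4Cl (3 equiv), toluene, 0 to 50 °C; aqueous HCl work-up
Reagents that add atoms: ammonium chloride, [NH4+].[Cl-]
Why: Aminolysis of the ester by the aluminium amide generated from AlMe3 and NH4Cl, which attacks the hindered conjugated ester at the carbonyl and leaves alkene geometry and the remote stereocentre unchanged.

**Union and chain functionalisation**

Step 15
Reactants: 13 (3aR,7aR)-5-iodo-3a-[(triisopropylsilyl)ethynyl]-7,7a-dihydro-1,3-benzodioxole-2,6(3aH)-dione; 22 (R,E)-2,4-dimethyloct-2-enamide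
Product: 23 (R,E)-N-{(3aR,7aR)-2,6-dioxo-3a-[(triisopropylsilyl)ethynyl]-3a,6,7,7a-tetrahydro-1,3-benzodioxol-5-yl}-2,4-dimethyloct-2-enamide
Conditions: CuI (20 mol %), N,N'-dimethylethylenediamine (40 mol %), K2CO3 (2 equiv), toluene, 60 °C
Reagents that add atoms: none
Why: Copper-catalysed Goldberg-type N-vinylation of a primary amide with a vinyl iodide: the alpha-iodoenone is an activated partner that should couple at moderate temperature, and the weak, insoluble base is chosen so that the C5 carbonate oxygen beta to the ketone is not eliminated.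

Step 16
Reactants: 23 amido-enone carbonate
Product: 24 (R,E)-N-{(3R,4R)-3,4-dihydroxy-6-oxo-3-[(triisopropylsilyl)ethynyl]cyclohex-1-en-1-yl}-2,4-dimethyloct-2-enamide
Conditions: K2CO3 (0.3 equiv), MeOH, 0 °C
Reagents that add atoms: none
Why: Transesterification of the five-membered cyclic carbonate with methanol to dimethyl carbonate and the cis-diol, done cold and before the last two palladium steps because zerovalent palladium would ionise an allylic and propargylic cyclic carbonate.

Step 17
Reactants: 24 silylalkyne diol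
Product: 25 (R,E)-N-[(3R,4R)-3-ethynyl-3,4-dihydroxy-6-oxocyclohex-1-en-1-yl]-2,4-dimethyloct-2-enamide
Conditions: Bu4NF (1.5 equiv), AcOH (1.5 equiv), THF, 0 to 25 °C
Reagents that add atoms: none
Why: Fluoride-induced protodesilylation of the alkynylsilane, buffered with acetic acid so that the beta-hydroxy ketone is not exposed to a strong base.

Step 18
Reactants: 25 terminal alkyne diol
Product: 26 (R,E)-N-{(3R,4R)-3,4-dihydroxy-6-oxo-3-[(E)-2-(tributylstannyl)ethenyl]cyclohex-1-en-1-yl}-2,4-dimethyloct-2-enamide
Conditions: PdCl2(PPh3)2 (3 mol %), Bu3SnH (1.2 equiv, slow addition), THF, 0 °C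
Reagents that add atoms: tributyltin hydride, CCCC[SnH](CCCC)CCCC
Why: Palladium-catalysed hydrostannylation of a terminal alkyne: syn addition gives the (E)-alkene and the fully substituted propargylic carbinol directs tin to the terminal carbon, while the terminal alkyne should react far faster than the trisubstituted amido-enone is reduced.

**Lower arm**

Step 19
Reactants: 27 cyclopentane-1,3-dione
Product: 28 2-(hydroxyimino)cyclopentane-1,3-dione
Conditions: NaNO2 (1.1 equiv), aqueous HCl, 0 °C
Reagents that add atoms: sodium nitrite, [Na+].[O-]N=O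
Why: Electrophilic nitrosation of the enol of a 1,3-dione at C2, followed by tautomerisation of the nitroso compound to the oxime.

Step 20
Reactants: 28 2-(hydroxyimino)cyclopentane-1,3-dione
Product: 29 2-amino-3-hydroxycyclopent-2-en-1-one hydrochloride
Conditions: H2 (1 atm), 10% Pd/C, HCl (1.1 equiv), MeOH, 25 °C
Reagents that add atoms: hydrogen chloride, Cl
Why: Catalytic hydrogenation of the oxime to the primary amine, trapped as its hydrochloride so that the alpha-amino ketone cannot self-condense, the enolised vinylogous acid resisting further reduction.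

Step 21
Reactants: 30 glutaconaldehyde potassium salt
Product: 31 (2E,4E)-5-bromopenta-2,4-dienal
Conditions: Ph3PBr2 (1.1 equiv), CH2Cl2, 0 to 25 °C; then I2 (2 mol %), 25 °C
Reagents that add atoms: dibromotriphenylphosphorane, BrP(Br)(c1ccccc1)(c1ccccc1)c1ccccc1
Why: Deoxybromination of the enolate oxygen through an oxyphosphonium salt (bromide adds, triphenylphosphine oxide leaves), after which a trace of iodine should equilibrate the dienal to the most stable all-E isomer.

Step 22
Reactants: 31 (2E,4E)-5-bromopenta-2,4-dienal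
Product: 32 (2E,4E)-5-bromopenta-2,4-dienoic acid
Conditions: NaClO2 (1.5 equiv), NaH2PO4, 2-methylbut-2-ene (10 equiv), tBuOH/H2O, 0 to 25 °C
Reagents that add atoms: sodium chlorite, [Na+].[O-]Cl=O
Why: Pinnick oxidation of the conjugated aldehyde, with 2-methylbut-2-ene scavenging hypochlorous acid so that the bromodiene is neither chlorinated nor isomerised.

Step 23
Reactants: 32 (2E,4E)-5-bromopenta-2,4-dienoic acid; 29 2-amino-3-hydroxycyclopent-2-en-1-one hydrochloride
Product: 34 (2E,4E)-5-bromo-N-(2-hydroxy-5-oxocyclopent-1-en-1-yl)penta-2,4-dienamide, via bromodienoyl chloride 33 (not isolated)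
Conditions: (COCl)2 (1.2 equiv), DMF (cat.), CH2Cl2, 0 to 25 °C; then 29 (1.1 equiv), Et3N (3.2 equiv), THF, 0 to 25 °C
Reagents that add atoms: oxalyl chloride, ClC(=O)C(Cl)=O (chlorine of 33 only)
Why: Acid chloride formation and acylation of the free-based amine; any O-acylated enol ester is itself an acyl donor and should transfer to nitrogen, so the amide is the resting product.

**Final coupling**

Step 24
Reactants: 26 alkenylstannane diol; 34 bromodienamide
Product: 35 (2E,4E,6E)-7-[(1S,6R)-3-{[(2E,4R)-2,4-dimethyloct-2-enoyl]amino}-1,6-dihydroxy-4-oxocyclohex-2-en-1-yl]-N-(2-hydroxy-5-oxocyclopent-1-en-1-yl)hepta-2,4,6-trienamide (target)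
Conditions: PdCl2(MeCN)2 (10 mol %), DMF, 25 °C, dark
Reagents that add atoms: none
Why: Stille coupling of an (E)-alkenylstannane with an electron-poor (E)-alkenyl bromide under ligand-free conditions at room temperature, which proceeds with retention at both alkenes to give the all-E triene, tolerates the free diol, enol and amide N–H groups, and should deliver the target without any later deprotection.

**Compound list**

1 | cyclohexa-1,3-diene | C1=CC=CCC1 | starting material
2 | cis-cyclohex-2-ene-1,4-diyl diacetate (meso) | CC(=O)O[C@@H]1C=C[C@H](OC(C)=O)CC1 | intermediate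
3 | (1S,4R)-4-hydroxycyclohex-2-en-1-yl acetate | CC(=O)O[C@@H]1C=C[C@H](O)CC1 | intermediate
4 | (S)-4-oxocyclohex-2-en-1-yl acetate | CC(=O)O[C@@H]1C=CC(=O)CC1 | intermediate
5 | (S)-3-iodo-4-oxocyclohex-2-en-1-yl acetate | CC(=O)O[C@@H]1C=C(I)C(=O)CC1 | intermediate
6 | (triisopropylsilyl)acetylene | C#C[Si](C(C)C)(C(C)C)C(C)C | starting material
7 | (S)-4-oxo-3-[(triisopropylsilyl)ethynyl]cyclohex-2-en-1-yl acetate | CC(=O)O[C@@H]1C=C(C#C[Si](C(C)C)(C(C)C)C(C)C)C(=O)CC1 | intermediate
8 | (1S,4R)-4-hydroxy-3-[(triisopropylsilyl)ethynyl]cyclohex-2-en-1-yl acetate (cis; key-step precursor) | CC(=O)O[C@@H]1C=C(C#C[Si](C(C)C)(C(C)C)C(C)C)[C@H](O)CC1 | intermediate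
9 | carbon dioxide | O=C=O | starting material
10 | (1R,4S)-4-acetoxy-2-[(triisopropylsilyl)ethynyl]cyclohex-2-en-1-yl hydrogen carbonate (present as its DBU salt) | CC(=O)O[C@@H]1C=C(C#C[Si](C(C)C)(C(C)C)C(C)C)[C@H](OC(=O)O)CC1 | intermediate
11 | (3aR,7aR)-3a-[(triisopropylsilyl)ethynyl]-3a,6,7,7a-tetrahydro-1,3-benzodioxol-2-one (cis-fused cyclic carbonate of (1R,2R)-2-[(triisopropylsilyl)ethynyl]cyclohex-3-ene-1,2-diol) | C1=C[C@@](O2)(C#C[Si](C(C)C)(C(C)C)C(C)C)[C@H](OC2=O)CC1 | intermediate
12 | (3aR,7aR)-3a-[(triisopropylsilyl)ethynyl]-7,7a-dihydro-1,3-benzodioxole-2,6(3aH)-dione (C1 ketone, C2=C3, carbonate on C4 and C5) | C1=C[C@@](O2)(C#C[Si](C(C)C)(C(C)C)C(C)C)[C@H](OC2=O)CC1=O | intermediate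
13 | (3aR,7aR)-5-iodo-3a-[(triisopropylsilyl)ethynyl]-7,7a-dihydro-1,3-benzodioxole-2,6(3aH)-dione | IC1=C[C@@](O2)(C#C[Si](C(C)C)(C(C)C)C(C)C)[C@H](OC2=O)CC1=O | intermediate
14 | hexanoyl chloride | CCCCCC(Cl)=O | starting material
15 | (R)-4-benzyloxazolidin-2-one | O=C1N[C@H](Cc2ccccc2)CO1 | starting material
16 | (R)-4-benzyl-3-hexanoyloxazolidin-2-one | CCCCCC(=O)N1[C@H](Cc2ccccc2)COC1=O | intermediate
17 | (R)-4-benzyl-3-[(R)-2-methylhexanoyl]oxazolidin-2-one | CCCC[C@@H](C)C(=O)N1[C@H](Cc2ccccc2)COC1=O | intermediate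
18 | (R)-2-methylhexan-1-ol | CCCC[C@@H](C)CO | intermediate
19 | ethyl 2-(triphenylphosphoranylidene)propanoate | CCOC(=O)C(C)=P(c1ccccc1)(c1ccccc1)c1ccccc1 | starting material
20 | (R)-2-methylhexanal | CCCC[C@@H](C)C=O | intermediate
21 | ethyl (R,E)-2,4-dimethyloct-2-enoate | CCCC[C@@H](C)/C=C(\C)C(=O)OCC | intermediate
22 | (R,E)-2,4-dimethyloct-2-enamide | CCCC[C@@H](C)/C=C(\C)C(N)=O | intermediate
23 | (R,E)-N-{(3aR,7aR)-2,6-dioxo-3a-[(triisopropylsilyl)ethynyl]-3a,6,7,7a-tetrahydro-1,3-benzodioxol-5-yl}-2,4-dimethyloct-2-enamide | CCCC[C@@H](C)/C=C(\C)C(=O)NC1=C[C@@](O2)(C#C[Si](C(C)C)(C(C)C)C(C)C)[C@H](OC2=O)CC1=O | intermediate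
24 | (R,E)-N-{(3R,4R)-3,4-dihydroxy-6-oxo-3-[(triisopropylsilyl)ethynyl]cyclohex-1-en-1-yl}-2,4-dimethyloct-2-enamide | CCCC[C@@H](C)/C=C(\C)C(=O)NC1=C[C@@](O)(C#C[Si](C(C)C)(C(C)C)C(C)C)[C@H](O)CC1=O | intermediate
25 | (R,E)-N-[(3R,4R)-3-ethynyl-3,4-dihydroxy-6-oxocyclohex-1-en-1-yl]-2,4-dimethyloct-2-enamide | CCCC[C@@H](C)/C=C(\C)C(=O)NC1=C[C@@](O)(C#C)[C@H](O)CC1=O | intermediate
26 | (R,E)-N-{(3R,4R)-3,4-dihydroxy-6-oxo-3-[(E)-2-(tributylstannyl)ethenyl]cyclohex-1-en-1-yl}-2,4-dimethyloct-2-enamide | CCCC[C@@H](C)/C=C(\C)C(=O)NC1=C[C@@](O)(/C=C/[Sn](CCCC)(CCCC)CCCC)[C@H](O)CC1=O | intermediate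
27 | cyclopentane-1,3-dione | O=C1CCC(=O)C1 | starting material
28 | 2-(hydroxyimino)cyclopentane-1,3-dione | ON=C1C(=O)CCC1=O | intermediate
29 | 2-amino-3-hydroxycyclopent-2-en-1-one hydrochloride | NC1=C(O)CCC1=O.Cl | intermediate
30 | glutaconaldehyde potassium salt (potassium (1E,3E)-5-oxopenta-1,3-dien-1-olate) | [K+].[O-]/C=C/C=C/C=O | starting material
31 | (2E,4E)-5-bromopenta-2,4-dienal | Br/C=C/C=C/C=O | intermediate
32 | (2E,4E)-5-bromopenta-2,4-dienoic acid | OC(=O)/C=C/C=C/Br | intermediate
33 | (2E,4E)-5-bromopenta-2,4-dienoyl chloride | ClC(=O)/C=C/C=C/Br | intermediate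
34 | (2E,4E)-5-bromo-N-(2-hydroxy-5-oxocyclopent-1-en-1-yl)penta-2,4-dienamide | O=C(/C=C/C=C/Br)NC1=C(O)CCC1=O | intermediate
35 | (2E,4E,6E)-7-[(1S,6R)-3-{[(2E,4R)-2,4-dimethyloct-2-enoyl]amino}-1,6-dihydroxy-4-oxocyclohex-2-en-1-yl]-N-(2-hydroxy-5-oxocyclopent-1-en-1-yl)hepta-2,4,6-trienamide | CCCC[C@@H](C)/C=C(\C)C(=O)NC1=C[C@@](O)(/C=C/C=C/C=C/C(=O)NC2=C(O)CCC2=O)[C@H](O)CC1=O | target

**Step count**

Total: 24 steps. Longest linear sequence: 14 steps (steps 1–9, 15–18 and 24, from cyclohexa-1,3-diene).

**Steps most likely to fail**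

1. Step 7. After ionisation the palladium allyl may lose a beta-hydrogen from C1 or C5 (each has one syn to the metal) faster than the carbonate oxygen closes onto the hindered, alkynyl-bearing C4, or the CO2 adduct of the secondary alkoxide may be too sparsely populated; material would then drain into elimination and redox isomerisation. The fallback sets out from 8 and returns at 11. PhSNa with Pd(PPh3)4 in THF should replace the acetate at the unhindered C2 with net retention to give (1R,4S)-4-(phenylsulfanyl)-2-[(triisopropylsilyl)ethynyl]cyclohex-2-en-1-ol F1. mCPBA at −78 °C should give (1R,4S)-4-(phenylsulfinyl)-2-[(triisopropylsilyl)ethynyl]cyclohex-2-en-1-ol F2. Mislow–Evans [2,3]-rearrangement with Et2NH in MeOH should carry oxygen suprafacially from C2 to C4, on the face of the C5 hydroxyl, to give (1R,2R)-2-[(triisopropylsilyl)ethynyl]cyclohex-3-ene-1,2-diol F3. 1,1'-Carbonyldiimidazole should then close this cis-diol to carbonate 11.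

2. Step 15. Under base and heat, enolisation of the C1 ketone toward C6 may expel the C5 carbonate oxygen (E1cB) faster than the C–N bond forms, and the diamine ligand may open the carbonate. The fallback sets out from 13 and returns at 23; it removes the ketone for the basic step. NaBH4/CeCl3 in MeOH at −78 °C should reduce 13 to (3aR,7aR)-6-hydroxy-5-iodo-3a-[(triisopropylsilyl)ethynyl]-3a,6,7,7a-tetrahydro-1,3-benzodioxol-2-one F4 (either C6 epimer serves). The same CuI/diamine/K2CO3 amidation with 22, now on a vinyl iodide with no acidic alpha-hydrogens, should give (R,E)-N-{(3aR,7aR)-6-hydroxy-2-oxo-3a-[(triisopropylsilyl)ethynyl]-3a,6,7,7a-tetrahydro-1,3-benzodioxol-5-yl}-2,4-dimethyloct-2-enamide F5. Dess–Martin oxidation of the allylic alcohol should then return amido-enone 23.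

3. Step 8. The radical chain may stall on this electron-poor alkene, oxygen may enter at the C3 end of the allyl radical to give the transposed enone, or peroxide may attack elsewhere. The fallback sets out from 11 and returns at 12; it uses a pericyclic path that can only oxygenate C1. SeO2 (catalytic) with tBuOOH in CH2Cl2 (ene reaction at C3, then [2,3]-shift back to C1) should give (3aR,7aR)-6-hydroxy-3a-[(triisopropylsilyl)ethynyl]-3a,6,7,7a-tetrahydro-1,3-benzodioxol-2-one F6 as a mixture of C6 epimers. Dess–Martin oxidation should then give enone 12.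

**Further compounds**

F1 | step 7 | (1R,4S)-4-(phenylsulfanyl)-2-[(triisopropylsilyl)ethynyl]cyclohex-2-en-1-ol | c1ccccc1S[C@@H]1C=C(C#C[Si](C(C)C)(C(C)C)C(C)C)[C@H](O)CC1
F2 | step 7 | (1R,4S)-4-(phenylsulfinyl)-2-[(triisopropylsilyl)ethynyl]cyclohex-2-en-1-ol (mixture at sulfur) | O=S(c1ccccc1)[C@@H]1C=C(C#C[Si](C(C)C)(C(C)C)C(C)C)[C@H](O)CC1
F3 | step 7 | (1R,2R)-2-[(triisopropylsilyl)ethynyl]cyclohex-3-ene-1,2-diol | C1=C[C@@](O)(C#C[Si](C(C)C)(C(C)C)C(C)C)[C@H](O)CC1
F4 | step 15 | (3aR,7aR)-6-hydroxy-5-iodo-3a-[(triisopropylsilyl)ethynyl]-3a,6,7,7a-tetrahydro-1,3-benzodioxol-2-one (C6 epimers) | IC1=C[C@@](O2)(C#C[Si](C(C)C)(C(C)C)C(C)C)[C@H](OC2=O)CC1O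
F5 | step 15 | (R,E)-N-{(3aR,7aR)-6-hydroxy-2-oxo-3a-[(triisopropylsilyl)ethynyl]-3a,6,7,7a-tetrahydro-1,3-benzodioxol-5-yl}-2,4-dimethyloct-2-enamide (C6 epimers) | CCCC[C@@H](C)/C=C(\C)C(=O)NC1=C[C@@](O2)(C#C[Si](C(C)C)(C(C)C)C(C)C)[C@H](OC2=O)CC1O
F6 | step 8 | (3aR,7aR)-6-hydroxy-3a-[(triisopropylsilyl)ethynyl]-3a,6,7,7a-tetrahydro-1,3-benzodioxol-2-one (C6 epimers) | C1=C[C@@](O2)(C#C[Si](C(C)C)(C(C)C)C(C)C)[C@H](OC2=O)CC1O
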